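**Retrosynthetic overview**

1. The strategy rests on C4 of the chroman (ring C): a benzylic CH bonded to C4a of ring A and to C1' of the acylphloroglucinol ring D, and β to C2, which carries ring B and O1. C4 is therefore the β-carbon, and C2 the carbonyl carbon, of a chalcone.
2. Target ⇒ pentabenzyl ether (hydrogenolysis) ⇒ C3'-bromo chroman (bromine–lithium exchange, lauroyl Weinreb amide). The bromine is put on ring D at the outset to mark C3', because a late Friedel–Crafts lauroylation would have to choose between ring D and C6/C8 of ring A and would expose the benzyl ethers and the C4–aryl bond to Lewis acid.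
3. 2,4-cis Chroman ⇒ 4H-chromene by ionic hydrogenation; C2 is set from C4.
4. Ring C, the only ring that is built, ⇒ bromo chalcone + 4-(benzyloxy)-2-hydroxyphenylboronic acid: rhodium/chiral diene 1,4-addition (C4–C4a, C4 stereocentre), hemiketalisation (O1–C2), dehydration.
5. Chalcone ⇒ 1,3,5-tris(benzyloxy)benzene (bromination, Vilsmeier formylation) + 4'-(benzyloxy)acetophenone; boronic acid ⇒ 4-bromoresorcinol. Rings A, B and D are bought as arenes.

Key step: step 6

Remark: chroman numbering is used (O1, C2, C3, C4, C4a, C5 to C8, C8a) and ring D carbons are primed, C1' being bonded to C4. The rotamers about the C4–C1' bond are taken to interconvert and are treated as one compound.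

**Route**

Step 1
Reactants: 1 1,3,5-tris(benzyloxy)benzene
Product: 2 1,3,5-tris(benzyloxy)-2-bromobenzene
Conditions: NBS (1.0 equiv), MeCN/CH2Cl2, 0 °C, dark
Reagents that add atoms: N-bromosuccinimide, O=C1CCC(=O)N1Br
Why: Electrophilic aromatic bromination of a phloroglucinol triether whose three free positions are equivalent, so one equivalent of NBS at 0 °C should stop at the mono-bromide, the first bromine lowering the reactivity of the ring toward a second.

Step 2
Reactants: 2 1,3,5-tris(benzyloxy)-2-bromobenzene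
Product: 4 2,4,6-tris(benzyloxy)-3-bromobenzaldehyde, via iminium chloride 3 (not isolated)
Conditions: POCl3 (1.5 equiv), DMF, 0 → 60 °C; then H2O, rt
Reagents that add atoms: N,N-dimethylformamide, CN(C)C=O; water, O
Why: Vilsmeier–Haack formylation: the two remaining ring positions are equivalent and each lies ortho, ortho and para to a benzyloxy group, so the chloroiminium ion attacks there to give iminium salt 3, which water hydrolyses to the aldehyde while the aryl bromide and the benzyl ethers are untouched.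

Step 3
Reactants: 4 2,4,6-tris(benzyloxy)-3-bromobenzaldehyde; 5 4'-(benzyloxy)acetophenone
Product: 7 (E)-1-[4-(benzyloxy)phenyl]-3-[2,4,6-tris(benzyloxy)-3-bromophenyl]prop-2-en-1-one, via aldol adduct 6 (not isolated)
Conditions: KOH (3 equiv), EtOH/THF, rt
Reagents that add atoms: none
Why: Claisen–Schmidt condensation: only 5 can form an enolate, 4 cannot enolise, and E1cB loss of hydroxide from aldol adduct 6 gives the conjugated enone as the more stable E isomer, the aryl bromide and the benzyl ethers being inert to KOH at room temperature.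

Step 4
Reactants: 8 4-bromoresorcinol
Product: 9 5-(benzyloxy)-2-bromophenol
Conditions: BnBr (1.0 equiv), K2CO3 (1.5 equiv), acetone, rt
Reagents that add atoms: benzyl bromide, BrCc1ccccc1
Why: Williamson etherification: the hydroxyl para to bromine is the less hindered one and gives the more nucleophilic phenoxide, so it should be benzylated first; the site of benzylation is to be confirmed by NOE, and the regioisomer and the bis-ether are removed by chromatography.

Step 5
Reactants: 9 5-(benzyloxy)-2-bromophenol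
Product: 12 [4-(benzyloxy)-2-hydroxyphenyl]boronic acid, via dilithio phenolate 10 (not isolated), via lithium borate 11 (not isolated)
Conditions: n-BuLi (2.2 equiv), THF, −78 °C; B(OiPr)3 (1.5 equiv), −78 °C → rt; 1 M HCl to pH 5
Reagents that add atoms: triisopropyl borate, CC(C)OB(OC(C)C)OC(C)C; water, O
Why: The first equivalent of n-BuLi deprotonates the phenol and the second effects bromine–lithium exchange (faster than benzylic deprotonation at −78 °C) to give 10, which B(OiPr)3 captures as borate 11; hydrolysis at pH 5 releases the boronic acid while limiting protodeboronation of the electron-rich ring.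

Step 6
Reactants: 7 (E)-1-[4-(benzyloxy)phenyl]-3-[2,4,6-tris(benzyloxy)-3-bromophenyl]prop-2-en-1-one; 12 [4-(benzyloxy)-2-hydroxyphenyl]boronic acid
Product: 15 (4R)-7-(benzyloxy)-2-[4-(benzyloxy)phenyl]-4-[2,4,6-tris(benzyloxy)-3-bromophenyl]-4H-chromene, via hydroxy ketone 13 (not isolated), via hemiketal 14 (not isolated)
Conditions: 12 (2.5 equiv), [RhCl(C2H4)2]2 (2.5 mol %), (S,S)-Ph-bod* [(1S,4S)-2,5-diphenylbicyclo[2.2.2]octa-2,5-diene, 5.5 mol %], KOH (0.5 equiv), dioxane/H2O 10:1, 40 °C, Ar; then pTsOH·H2O (10 mol %), 4 Å MS, CH2Cl2, 0 °C → rt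
Reagents that add atoms: none
Why: KOH converts [RhCl(C2H4)2]2 and the diene into a diene-bound Rh–OH species (monovalent rhodium) that transmetalates with 12; the arylrhodium inserts the enone of 7 so that the aryl carbon bonds to Cβ (C4–C4a), and water protonates the oxa-π-allylrhodium to release 13. The closest known reaction is the rhodium–chiral diene (Hayashi–Miyaura) asymmetric 1,4-addition of arylboronic acids, 2-hydroxyarylboronic acids included, to (E)-β-aryl enones with closure to chroman derivatives. Ring C closes by 6-exo-trig addition of the ortho-phenol to the C2 ketone (O1–C2) to give 14, and pTsOH over molecular sieves ionises the hemiketal and removes a C3 proton to leave the conjugated enol ether 15. C4 is set by the catalyst alone: by analogy with its additions to other (E)-enones, (S,S)-Ph-bod* should deliver the aryl group to the Si face of Cβ (ring D > Cα > H), which gives 4R, and the (R,R)-ligand is taken if a first run shows the opposite sense. The step needs 1,4- over 1,2-addition, which arylrhodium species give with enones; a single orientation of ring A, fixed because 12 carries both C4a and the O1 hydroxyl; and an intact C–Br bond, which monovalent rhodium should leave alone at 40 °C. The 2,6-dialkoxyaryl group at Cβ slows insertion, so 12 is used in excess to offset protodeboronation.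

Step 7
Reactants: 15 (4R)-7-(benzyloxy)-2-[4-(benzyloxy)phenyl]-4-[2,4,6-tris(benzyloxy)-3-bromophenyl]-4H-chromene
Product: 17 (2R,4R)-7-(benzyloxy)-2-[4-(benzyloxy)phenyl]-4-[2,4,6-tris(benzyloxy)-3-bromophenyl]chroman, via oxocarbenium trifluoroacetate 16 (not isolated)
Conditions: Et3SiH (3 equiv), CF3CO2H (5 equiv), CH2Cl2, −20 → 0 °C
Reagents that add atoms: none
Why: Ionic hydrogenation: CF3CO2H protonates the enol ether at C3 to the ring B-stabilised oxocarbenium ion 16, and Et3SiH should deliver hydride to C2 on the face anti to the pseudoaxial ring D at C4, so that H2 and H4 come out cis (2R from 4R), low temperature and short contact time protecting the benzyl ethers and the new C2–O1 bond.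

Step 8
Reactants: 18 lauric acid
Product: 20 N-methoxy-N-methyldodecanamide, via acyl imidazole 19 (not isolated)
Conditions: 1,1'-carbonyldiimidazole (1.1 equiv), CH2Cl2, rt; then MeNHOMe·HCl (1.2 equiv), rt
Reagents that add atoms: N,O-dimethylhydroxylamine hydrochloride, CNOC.Cl
Why: Weinreb amide formation: 1,1'-carbonyldiimidazole turns the acid into acyl imidazole 19 with loss of CO2, and the amine, freed from its hydrochloride by the imidazole formed, displaces imidazole.

Step 9
Reactants: 17 (2R,4R)-7-(benzyloxy)-2-[4-(benzyloxy)phenyl]-4-[2,4,6-tris(benzyloxy)-3-bromophenyl]chroman; 20 N-methoxy-N-methyldodecanamide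
Product: 23 1-{2,4,6-tris(benzyloxy)-3-[(2R,4R)-7-(benzyloxy)-2-[4-(benzyloxy)phenyl]chroman-4-yl]phenyl}dodecan-1-one, via aryllithium 21 (not isolated), via lithium hemiaminal 22 (not isolated)
Conditions: n-BuLi (1.1 equiv), THF, −78 °C; 20 (1.5 equiv), −78 → −20 °C; 1 M HCl, 0 °C
Reagents that add atoms: none
Why: Bromine–lithium exchange at −78 °C outruns deprotonation and gives an aryllithium held between two alkoxy groups, which adds to the amide (Weinreb ketone synthesis) to give the chelated adduct 22 that cannot add a second time and collapses to the ketone on work-up; the site of acylation is fixed by the position of the bromine, and C2–H and C4–H are not deprotonated under these conditions.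

Step 10
Reactants: 23 1-{2,4,6-tris(benzyloxy)-3-[(2R,4R)-7-(benzyloxy)-2-[4-(benzyloxy)phenyl]chroman-4-yl]phenyl}dodecan-1-one
Product: 24 1-{2,4,6-trihydroxy-3-[(2R,4R)-7-hydroxy-2-(4-hydroxyphenyl)chroman-4-yl]phenyl}dodecan-1-one
Conditions: H2 (1 atm), Pd/C (10% Pd), EtOAc/MeOH, rt, then handling under Ar
Reagents that add atoms: none
Why: Hydrogenolysis of the five aryl benzyl ethers over Pd/C at 1 atm under neutral conditions, which the hindered, hydrogen-bonded aryl ketone, the chroman C2–O1 bond and the two stereocentres should survive.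

**Compound list**

1 | 1,3,5-tris(benzyloxy)benzene | c1c(OCc2ccccc2)cc(OCc2ccccc2)cc1OCc1ccccc1 | starting material
2 | 1,3,5-tris(benzyloxy)-2-bromobenzene | Brc1c(OCc2ccccc2)cc(OCc2ccccc2)cc1OCc1ccccc1 | intermediate
3 | N-{[2,4,6-tris(benzyloxy)-3-bromophenyl]methylidene}-N-methylmethanaminium chloride (formed in the flask) | C[N+](C)=Cc1c(OCc2ccccc2)c(Br)c(OCc2ccccc2)cc1OCc1ccccc1.[Cl-] | intermediate
4 | 2,4,6-tris(benzyloxy)-3-bromobenzaldehyde | O=Cc1c(OCc2ccccc2)c(Br)c(OCc2ccccc2)cc1OCc1ccccc1 | intermediate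
5 | 4'-(benzyloxy)acetophenone | CC(=O)c1ccc(OCc2ccccc2)cc1 | starting material
6 | 1-[4-(benzyloxy)phenyl]-3-hydroxy-3-[2,4,6-tris(benzyloxy)-3-bromophenyl]propan-1-one, racemic (formed in the flask) | O=C(CC(O)c1c(OCc2ccccc2)c(Br)c(OCc2ccccc2)cc1OCc1ccccc1)c1ccc(OCc2ccccc2)cc1 | intermediate
7 | (E)-1-[4-(benzyloxy)phenyl]-3-[2,4,6-tris(benzyloxy)-3-bromophenyl]prop-2-en-1-one | O=C(/C=C/c1c(OCc2ccccc2)c(Br)c(OCc2ccccc2)cc1OCc1ccccc1)c1ccc(OCc2ccccc2)cc1 | intermediate
8 | 4-bromoresorcinol | Oc1ccc(Br)c(O)c1 | starting material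
9 | 5-(benzyloxy)-2-bromophenol | Oc1cc(OCc2ccccc2)ccc1Br | intermediate
10 | lithium 5-(benzyloxy)-2-lithiophenolate (formed in the flask) | [Li]Oc1cc(OCc2ccccc2)ccc1[Li] | intermediate
11 | dilithium [4-(benzyloxy)-2-oxidophenyl]tris(propan-2-yloxy)borate (formed in the flask) | [Li+].[Li+].[O-]c1cc(OCc2ccccc2)ccc1[B-](OC(C)C)(OC(C)C)OC(C)C | intermediate
12 | [4-(benzyloxy)-2-hydroxyphenyl]boronic acid | OB(O)c1ccc(OCc2ccccc2)cc1O | intermediate
13 | (3R)-3-[4-(benzyloxy)-2-hydroxyphenyl]-1-[4-(benzyloxy)phenyl]-3-[2,4,6-tris(benzyloxy)-3-bromophenyl]propan-1-one (formed in the flask) | c1(OCc2ccccc2)cc(OCc2ccccc2)c(Br)c(OCc2ccccc2)c1[C@@H](c1ccc(OCc2ccccc2)cc1O)CC(=O)c1ccc(OCc2ccccc2)cc1 | intermediate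
14 | (4R)-7-(benzyloxy)-2-[4-(benzyloxy)phenyl]-4-[2,4,6-tris(benzyloxy)-3-bromophenyl]chroman-2-ol, both C2 epimers (formed in the flask) | c1(OCc2ccccc2)cc(OCc2ccccc2)c(Br)c(OCc2ccccc2)c1[C@@H]1CC(O)(c2ccc(OCc3ccccc3)cc2)Oc2cc(OCc3ccccc3)ccc21 | intermediate
15 | (4R)-7-(benzyloxy)-2-[4-(benzyloxy)phenyl]-4-[2,4,6-tris(benzyloxy)-3-bromophenyl]-4H-chromene | c1(OCc2ccccc2)cc(OCc2ccccc2)c(Br)c(OCc2ccccc2)c1[C@@H]1C=C(c2ccc(OCc3ccccc3)cc2)Oc2cc(OCc3ccccc3)ccc21 | intermediate
16 | (4R)-7-(benzyloxy)-2-[4-(benzyloxy)phenyl]-4-[2,4,6-tris(benzyloxy)-3-bromophenyl]-3,4-dihydrochromenylium trifluoroacetate (formed in the flask) | c1(OCc2ccccc2)cc(OCc2ccccc2)c(Br)c(OCc2ccccc2)c1[C@@H]1CC(c2ccc(OCc3ccccc3)cc2)=[O+]c2cc(OCc3ccccc3)ccc21.[O-]C(=O)C(F)(F)F | intermediate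
17 | (2R,4R)-7-(benzyloxy)-2-[4-(benzyloxy)phenyl]-4-[2,4,6-tris(benzyloxy)-3-bromophenyl]chroman (2,4-cis) | c1(OCc2ccccc2)cc(OCc2ccccc2)c(Br)c(OCc2ccccc2)c1[C@@H]1C[C@H](c2ccc(OCc3ccccc3)cc2)Oc2cc(OCc3ccccc3)ccc21 | intermediate
18 | lauric acid (dodecanoic acid) | CCCCCCCCCCCC(=O)O | starting material
19 | 1-(1H-imidazol-1-yl)dodecan-1-one (formed in the flask) | CCCCCCCCCCCC(=O)n1ccnc1 | intermediate
20 | N-methoxy-N-methyldodecanamide | CCCCCCCCCCCC(=O)N(C)OC | intermediate
21 | {2,4,6-tris(benzyloxy)-3-[(2R,4R)-7-(benzyloxy)-2-[4-(benzyloxy)phenyl]chroman-4-yl]phenyl}lithium (formed in the flask) | [Li]c1c(OCc2ccccc2)cc(OCc2ccccc2)c([C@@H]2C[C@H](c3ccc(OCc4ccccc4)cc3)Oc3cc(OCc4ccccc4)ccc32)c1OCc1ccccc1 | intermediate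
22 | lithium 1-{2,4,6-tris(benzyloxy)-3-[(2R,4R)-7-(benzyloxy)-2-[4-(benzyloxy)phenyl]chroman-4-yl]phenyl}-1-[methoxy(methyl)amino]dodecan-1-olate, both epimers at the new carbon (formed in the flask) | CCCCCCCCCCCC(O[Li])(N(C)OC)c1c(OCc2ccccc2)cc(OCc2ccccc2)c([C@@H]2C[C@H](c3ccc(OCc4ccccc4)cc3)Oc3cc(OCc4ccccc4)ccc32)c1OCc1ccccc1 | intermediate
23 | 1-{2,4,6-tris(benzyloxy)-3-[(2R,4R)-7-(benzyloxy)-2-[4-(benzyloxy)phenyl]chroman-4-yl]phenyl}dodecan-1-one | CCCCCCCCCCCC(=O)c1c(OCc2ccccc2)cc(OCc2ccccc2)c([C@@H]2C[C@H](c3ccc(OCc4ccccc4)cc3)Oc3cc(OCc4ccccc4)ccc32)c1OCc1ccccc1 | intermediate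
24 | 1-{2,4,6-trihydroxy-3-[(2R,4R)-7-hydroxy-2-(4-hydroxyphenyl)chroman-4-yl]phenyl}dodecan-1-one | CCCCCCCCCCCC(=O)c1c(O)cc(O)c([C@@H]2C[C@H](c3ccc(O)cc3)Oc3cc(O)ccc32)c1O | target

**Step count**

Total: 10 steps. Longest linear sequence: 7 steps (steps 1, 2, 3, 6, 7, 9, 10).

**Steps most likely to fail**

1. Step 6. What may go wrong: migratory insertion of the arylrhodium species into the hindered, electron-rich enone is slow, so that protodeboronation of 12 uses up the nucleophile, or the two faces of Cβ are not told apart well enough. The fallback sets out from 5 and 2 and comes back at 15; it forms the C4–C1' bond instead and gives up catalyst control. Ketone 5 would be condensed with commercial 4-(benzyloxy)-2-hydroxybenzaldehyde (O=Cc1ccc(OCc2ccccc2)cc1O; HCl gas, EtOAc, 0 °C) to give 7-(benzyloxy)-2-[4-(benzyloxy)phenyl]chromenylium chloride F1. Arene 2 would then add through one of its two equivalent free positions to C4 of F1 (MeCN, NaOAc, rt; the known addition of electron-rich arenes to flavylium ions) to give the racemic 4H-chromene F2. Preparative HPLC on a chiral stationary phase would separate 15 from its (4S)-enantiomer F3.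

2. Step 9. What may go wrong: proton transfer from the α-methylene group of 20, or from a benzylic OCH2 group, to the hindered aryllithium competes with addition and returns the bromine-free arene. The fallback sets out from 17 by way of 21 and comes back at 23. Aryllithium 21, made as in step 9, would be trapped at −78 °C with dodecanal (CCCCCCCCCCCC=O), which adds faster than it is deprotonated, and aqueous HCl work-up would give 1-{2,4,6-tris(benzyloxy)-3-[(2R,4R)-7-(benzyloxy)-2-[4-(benzyloxy)phenyl]chroman-4-yl]phenyl}dodecan-1-ol F4 as a mixture of carbinol epimers. Dess–Martin periodinane (CH2Cl2, NaHCO3, rt) would oxidise F4 to 23.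

3. Step 7. What may go wrong: hydride reaches C2 on the wrong face, or the acid removes benzyl groups, reopens the C2–O1 bond with over-reduction to the open chain, or protonates ring D at C1' with cleavage of the C4–aryl bond. The fallback sets out from 13 and comes back at 17; it sets C2 by reagent control under non-acidic conditions. Hydroxy ketone 13, obtained by leaving out the pTsOH treatment of step 6, would be reduced with BH3·SMe2 and the (R)-2-methyl-CBS-oxazaborolidine (Corey–Bakshi–Shibata reduction) to (1S,3R)-3-[4-(benzyloxy)-2-hydroxyphenyl]-1-[4-(benzyloxy)phenyl]-3-[2,4,6-tris(benzyloxy)-3-bromophenyl]propan-1-ol F5. A Mitsunobu etherification (PPh3, DIAD, THF, 0 °C) would then close ring C by attack of the phenol with inversion at the carbinol carbon to give 17.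

**Further compounds**

F1 | step 6 | 7-(benzyloxy)-2-[4-(benzyloxy)phenyl]chromenylium chloride | [Cl-].[o+]1c(-c2ccc(OCc3ccccc3)cc2)ccc2ccc(OCc3ccccc3)cc12
F2 | step 6 | racemic 7-(benzyloxy)-2-[4-(benzyloxy)phenyl]-4-[2,4,6-tris(benzyloxy)-3-bromophenyl]-4H-chromene | c1(OCc2ccccc2)cc(OCc2ccccc2)c(Br)c(OCc2ccccc2)c1C1C=C(c2ccc(OCc3ccccc3)cc2)Oc2cc(OCc3ccccc3)ccc21
F3 | step 6 | (4S)-7-(benzyloxy)-2-[4-(benzyloxy)phenyl]-4-[2,4,6-tris(benzyloxy)-3-bromophenyl]-4H-chromene | c1(OCc2ccccc2)cc(OCc2ccccc2)c(Br)c(OCc2ccccc2)c1[C@H]1C=C(c2ccc(OCc3ccccc3)cc2)Oc2cc(OCc3ccccc3)ccc21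
F4 | step 9 | 1-{2,4,6-tris(benzyloxy)-3-[(2R,4R)-7-(benzyloxy)-2-[4-(benzyloxy)phenyl]chroman-4-yl]phenyl}dodecan-1-ol, both carbinol epimers | CCCCCCCCCCCC(O)c1c(OCc2ccccc2)cc(OCc2ccccc2)c([C@@H]2C[C@H](c3ccc(OCc4ccccc4)cc3)Oc3cc(OCc4ccccc4)ccc32)c1OCc1ccccc1
F5 | step 7 | (1S,3R)-3-[4-(benzyloxy)-2-hydroxyphenyl]-1-[4-(benzyloxy)phenyl]-3-[2,4,6-tris(benzyloxy)-3-bromophenyl]propan-1-ol | c1(OCc2ccccc2)cc(OCc2ccccc2)c(Br)c(OCc2ccccc2)c1[C@@H](c1ccc(OCc2ccccc2)cc1O)C[C@H](O)c1ccc(OCc2ccccc2)cc1
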